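Percent of the substrate charged is the unit of every reading below, so I can ask straight away how much of the charge ends up as target, and only then how fast it gets there.

| setting | grey | amber | Friday's | Sunday's | Tuesday's | Saturday's |
|---|---|---|---|---|---|---|
| substrate | 0.20 mM | 0.20 mM | 0.20 mM | 0.20 mM | 0.20 mM | 0.20 mM |
| capture agent | 0.040 mM | 0.090 mM | 0.0600 mM | 0.0600 mM | 0.0600 mM | 0.0600 mM |
| temperature | 35 °C | 78 °C | 65 °C | 115 °C | 90 °C | 40 °C |
| remark | run made earlier | run made earlier |  |  |  |  |
| time |  |  | 2.0 min | 2.0 min | 2.0 min | 2.0 min |

grey run (percent of the substrate charged)

| time / min | target / % | substrate / % |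
|---|---|---|
| 0.667 | 56.9 | 0 |
| 2.00 | 88.5 | 0 |
| 3.00 | 89.8 | 0.5 |
| 4.00 | 89.6 | 0 |
| 6.00 | 90.9 | 0.2 |

amber run (percent of the substrate charged)

| time / s | target / % | substrate / % |
|---|---|---|
| 10.0 | 90.2 | 0.3 |
| 12.0 | 89.7 | 0 |
| 25.0 | 89.8 | 0.2 |
| 50.0 | 90.0 | 0.5 |

(each reading ± 0.5 percentage points)

- the flask with the highest amount of target, in percent of the substrate charged ("all alike" if they lie within 1.5 percentage points) (Friday's / Sunday's / Tuesday's / Saturday's / all alike)
- final target, as a percentage of the substrate charged, in Friday's
- final target, as a percentage of the substrate charged, in Sunday's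
- final target, as a percentage of the substrate charged, in Tuesday's
- final target, as a percentage of the substrate charged, in Saturday's



1. End state first. Grey's last 3 readings and amber's 4 are flat, and together they average 90.0 %. I carry 10 percentage points as the gap, the part of the charge that does not stand as target once the readings are flat.

2. Objection: the gap may move with the settings. Grey's flat readings average 90.1 % and amber's 89.9 %, a difference of 0.18 points against a scatter of 0.5 points per reading. But temperature and capture agent changed together between those runs, so two effects could cancel. Friday's lies inside both ranges but off the line from grey to amber, so these two runs cannot rule out such a cancellation there. Sunday's is hotter than amber, so it lies outside the tested range. The difference between the two runs stays below the margin, so I keep the gap as an estimate for the new flasks, with this doubt left open.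

3. Second objection: target might be lost on standing. Amber reads 90.2 % at 10.0 s and 90.0 % at 50.0 s, which shows no loss. Sunday's is hotter and runs longer, though, so this doubt stays open.

4. Now speed. Saturday's is the risk, with 2.0 min at 40 °C. Grey at that same time reads 88.5 %, which is 1.5 points under the plateau, right at the margin. But grey is colder, so I put Saturday's between 88.5 % and 90.0 %, and the other flasks at 90.0 %, which makes them alike.

5. The forecast says all alike, with 90 % for Friday's, 89.5 % for Sunday's, 90 % for Tuesday's and 89.8 % for Saturday's, reasoning that “the yield looks insensitive to both, barring a coincidental cancellation”.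

6. The flasks give all alike: 90.3 % in Friday's, 89.9 % in Sunday's, 90.2 % in Tuesday's and 89.8 % in Saturday's. Friday's stands 0.50 points above Saturday's, less than the margin. Substrate is the limiting reagent: Friday's ends with 0 % of it, against 98 % of the capture agent. Sunday's holds its target over ten times the time.

    substrate → intermediate A (k = 0.346 s⁻¹, Ea = 81.0 kJ mol⁻¹)
    intermediate A → intermediate B (k = 0.0647 s⁻¹, Ea = 94.0 kJ mol⁻¹)
    intermediate B → intermediate C (k = 1.70 s⁻¹, Ea = 74.0 kJ mol⁻¹)
    intermediate C → target (k = 0.281 s⁻¹, Ea = 76.0 kJ mol⁻¹)
    intermediate B + capture agent → trapped intermediate (k = 526 L mol⁻¹ s⁻¹, Ea = 37.0 kJ mol⁻¹)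
    intermediate B → decomposed reagent (k = 0.162 s⁻¹, Ea = 76.0 kJ mol⁻¹)
    (constants at 40 °C)

The gap of 10 points is mainly material leaving intermediate B as decomposed reagent. With that conversion taken away, Sunday's reaches 99.9 % of target instead of 89.9 %, and that step accounts for 99.0 % of what is missing. Sunday's holds 9.94 % decomposed reagent and 0.107 % trapped intermediate, together 10 points. A neighbour of Friday's, charged with a quarter of the capture agent, gives 90.7 % of target, 0.70 points above the plateau, with 9.15 % decomposed reagent and 0.146 % trapped intermediate.

The earlier runs and the new flask are simulated for an exercise.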